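**Retrosynthetic overview**
1. Target 14 ⇐ acid removal of the MOM and trityl groups from enal 12 ⇐ Wittig two-carbon homologation of benzodioxane aldehyde 10.
2. Key step: the whole 1,4-dioxane ring of 10 is made in one flask from cis-epoxide 7 and 4-fluoro-3-hydroxybenzaldehyde 8. The phenoxide opens the epoxide at the benzylic carbon (SN2, inversion), then the freed alkoxide displaces the fluoride para to CHO (SNAr, retention), so cis-epoxide gives trans-dioxane and the formyl group fixes the regiochemistry.
3. 7 ⇐ cis-glycidate 5 (reduction, tritylation) ⇐ catalytic asymmetric epoxidation of Z-cinnamate 4 ⇐ Z-selective olefination of MOM-protected syringaldehyde 2.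
4. Ring order: oxirane first (the only stereo-defining step), then the dioxane ring onto the existing benzene ring, consuming the oxirane.

Assumption: compounds 3, 8, 11 and the manganese salen chloride catalyst in both enantiomeric forms are taken as catalogue items.

**Route**

Step 1
Reactants: 1 4-hydroxy-3,5-dimethoxybenzaldehyde (syringaldehyde)
Product: 2 3,5-dimethoxy-4-(methoxymethoxy)benzaldehyde
Conditions: MOMCl, iPr2NEt, CH2Cl2, 0 °C → rt
Reagents that add atoms: chloromethyl methyl ether (MOMCl), COCCl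
Why: O-alkylation of the acidic phenol (Williamson-type acetal formation) gives a base-stable MOM ether, so that no phenoxide para to the later benzylic epoxide can open it to a quinone methide and scramble the benzylic centre.

Step 2
Reactants: 2 3,5-dimethoxy-4-(methoxymethoxy)benzaldehyde; 3 ethyl 2-(diphenoxyphosphoryl)acetate
Product: 4 ethyl (2Z)-3-[3,5-dimethoxy-4-(methoxymethoxy)phenyl]prop-2-enoate
Conditions: NaH, THF, −78 → 0 °C
Reagents that add atoms: none
Why: Ando variant of the Horner–Wadsworth–Emmons olefination, in which the electron-poor diaryl phosphonate collapses fast and irreversibly from the kinetic adduct and gives the Z-enoate (typically ≥ 9:1 with aromatic aldehydes, E isomer removed by chromatography).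

Step 3
Reactants: 4 ethyl (2Z)-3-[3,5-dimethoxy-4-(methoxymethoxy)phenyl]prop-2-enoate
Product: 5 ethyl (2R,3R)-3-[3,5-dimethoxy-4-(methoxymethoxy)phenyl]oxirane-2-carboxylate
Conditions: (R,R)-[N,N'-bis(3,5-di-tert-butylsalicylidene)cyclohexane-1,2-diaminato]manganese chloride (C36H52ClMnN2O2, trivalent manganese, 6 mol %), 4-phenylpyridine N-oxide (0.25 equiv), aq NaOCl buffered to pH 11.3 with Na2HPO4, CH2Cl2, 4 °C
Reagents that add atoms: sodium hypochlorite, [Na+].[O-]Cl
Why: Jacobsen–Katsuki asymmetric epoxidation, for which Z-cinnamate esters (electron-rich aryl included) are a privileged class; the (R,R)-catalyst delivers oxygen to the face that gives the (2R,3R) cis-glycidate, so both stereocentres of the target originate here (about 93–96 % ee expected, minor trans-epoxide separable).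

Step 4
Reactants: 5 ethyl (2R,3R)-3-[3,5-dimethoxy-4-(methoxymethoxy)phenyl]oxirane-2-carboxylate
Product: 6 [(2S,3R)-3-[3,5-dimethoxy-4-(methoxymethoxy)phenyl]oxiran-2-yl]methanol
Conditions: NaBH4, EtOH, 0 °C → rt
Reagents that add atoms: none
Why: chemoselective borohydride reduction of an α-oxygen-activated ester leaves the epoxide untouched under non-acidic conditions; no stereocentre is affected (the descriptor at C2 changes from R to S only because the CIP priorities change).

Step 5
Reactants: 6 [(2S,3R)-3-[3,5-dimethoxy-4-(methoxymethoxy)phenyl]oxiran-2-yl]methanol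
Product: 7 (2R,3S)-2-[3,5-dimethoxy-4-(methoxymethoxy)phenyl]-3-[(triphenylmethoxy)methyl]oxirane
Conditions: TrCl, Et3N, DMAP (cat.), CH2Cl2, 0 °C → rt
Reagents that add atoms: trityl chloride (TrCl), ClC(c1ccccc1)(c1ccccc1)c1ccccc1
Why: tritylation of the primary alcohol installs a base-stable, non-migrating group that shuts down Payne rearrangement and a competing seven-membered SNAr closure in the next step, and it falls off later under the same acid as the MOM group.

Step 6
Reactants: 7 (2R,3S)-2-[3,5-dimethoxy-4-(methoxymethoxy)phenyl]-3-[(triphenylmethoxy)methyl]oxirane; 8 4-fluoro-3-hydroxybenzaldehyde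
Product: 10 (2S,3S)-3-[3,5-dimethoxy-4-(methoxymethoxy)phenyl]-2-[(triphenylmethoxy)methyl]-2,3-dihydro-1,4-benzodioxine-6-carbaldehyde, via ring-opened fluoro alcohol 9 (not isolated)
Conditions: Cs2CO3 (2.5 equiv), DMF, 70 °C then 100 °C
Reagents that add atoms: none
Why: tandem SN2 epoxide opening and intramolecular SNAr, both established reaction types: the phenoxide (itself too electron-rich to suffer SNAr) attacks the benzylic, inductively less deactivated epoxide carbon with inversion (R → S), and the resulting C2 alkoxide then displaces the fluoride now activated by the para formyl group with retention at carbon, so the cis-epoxide is converted stereospecifically into the trans (2S,3S) dioxane with the oxygen para to CHO on the CH2O-bearing carbon.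

Step 7
Reactants: 10 (2S,3S)-3-[3,5-dimethoxy-4-(methoxymethoxy)phenyl]-2-[(triphenylmethoxy)methyl]-2,3-dihydro-1,4-benzodioxine-6-carbaldehyde; 11 (triphenylphosphoranylidene)acetaldehyde
Product: 12 (2E)-3-{(2S,3S)-3-[3,5-dimethoxy-4-(methoxymethoxy)phenyl]-2-[(triphenylmethoxy)methyl]-2,3-dihydro-1,4-benzodioxin-6-yl}prop-2-enal
Conditions: toluene, 90 °C (1.3 equiv of 11)
Reagents that add atoms: none
Why: Wittig olefination with the stabilised formyl ylide gives the E-enal directly under neutral conditions that touch neither the acetal, the trityl ether nor the stereocentres.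

Step 8
Reactants: 12 (2E)-3-{(2S,3S)-3-[3,5-dimethoxy-4-(methoxymethoxy)phenyl]-2-[(triphenylmethoxy)methyl]-2,3-dihydro-1,4-benzodioxin-6-yl}prop-2-enal
Product: 14 (2E)-3-[(2S,3S)-3-(4-hydroxy-3,5-dimethoxyphenyl)-2-(hydroxymethyl)-2,3-dihydro-1,4-benzodioxin-6-yl]prop-2-enal, via detritylated MOM ether 13 (not isolated)
Conditions: 3 M aq HCl, THF, 40 °C
Reagents that add atoms: none
Why: acid-catalysed trityl ether solvolysis followed by MOM acetal hydrolysis frees both hydroxyl groups without affecting the enal, and any reversible ionisation at the benzylic C–O bond can only return to the thermodynamically favoured trans isomer because the adjacent CH2OH-bearing centre is fixed.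

**Compound list**
1 | 4-hydroxy-3,5-dimethoxybenzaldehyde (syringaldehyde) | COc1cc(C=O)cc(OC)c1O | starting material
2 | 3,5-dimethoxy-4-(methoxymethoxy)benzaldehyde | COCOc1c(OC)cc(C=O)cc1OC | intermediate
3 | ethyl 2-(diphenoxyphosphoryl)acetate | CCOC(=O)CP(=O)(Oc1ccccc1)Oc1ccccc1 | starting material
4 | ethyl (2Z)-3-[3,5-dimethoxy-4-(methoxymethoxy)phenyl]prop-2-enoate | CCOC(=O)/C=C\c1cc(OC)c(OCOC)c(OC)c1 | intermediate
5 | ethyl (2R,3R)-3-[3,5-dimethoxy-4-(methoxymethoxy)phenyl]oxirane-2-carboxylate (cis) | COCOc1c(OC)cc(cc1OC)[C@H]2O[C@H]2C(=O)OCC | intermediate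
6 | [(2S,3R)-3-[3,5-dimethoxy-4-(methoxymethoxy)phenyl]oxiran-2-yl]methanol (cis) | COCOc1c(OC)cc(cc1OC)[C@H]2O[C@H]2CO | intermediate
7 | (2R,3S)-2-[3,5-dimethoxy-4-(methoxymethoxy)phenyl]-3-[(triphenylmethoxy)methyl]oxirane (cis; aryl carbon R, CH2OTr carbon S) | COCOc1c(OC)cc(cc1OC)[C@H]2O[C@H]2COC(c3ccccc3)(c4ccccc4)c5ccccc5 | intermediate
8 | 4-fluoro-3-hydroxybenzaldehyde | O=Cc1ccc(F)c(O)c1 | starting material
9 | 3-{(1S,2S)-1-[3,5-dimethoxy-4-(methoxymethoxy)phenyl]-2-hydroxy-3-(triphenylmethoxy)propoxy}-4-fluorobenzaldehyde | COCOc1c(OC)cc(cc1OC)[C@H](Oc2cc(C=O)ccc2F)[C@@H](O)COC(c3ccccc3)(c4ccccc4)c5ccccc5 | intermediate (not isolated)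
10 | (2S,3S)-3-[3,5-dimethoxy-4-(methoxymethoxy)phenyl]-2-[(triphenylmethoxy)methyl]-2,3-dihydro-1,4-benzodioxine-6-carbaldehyde (trans) | COCOc1c(OC)cc(cc1OC)[C@@H]2Oc3cc(C=O)ccc3O[C@H]2COC(c4ccccc4)(c5ccccc5)c6ccccc6 | intermediate
11 | (triphenylphosphoranylidene)acetaldehyde | O=CC=P(c1ccccc1)(c2ccccc2)c3ccccc3 | starting material
12 | (2E)-3-{(2S,3S)-3-[3,5-dimethoxy-4-(methoxymethoxy)phenyl]-2-[(triphenylmethoxy)methyl]-2,3-dihydro-1,4-benzodioxin-6-yl}prop-2-enal | COCOc1c(OC)cc(cc1OC)[C@@H]2Oc3cc(/C=C/C=O)ccc3O[C@H]2COC(c4ccccc4)(c5ccccc5)c6ccccc6 | intermediate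
13 | (2E)-3-{(2S,3S)-3-[3,5-dimethoxy-4-(methoxymethoxy)phenyl]-2-(hydroxymethyl)-2,3-dihydro-1,4-benzodioxin-6-yl}prop-2-enal | COCOc1c(OC)cc(cc1OC)[C@@H]2Oc3cc(/C=C/C=O)ccc3O[C@H]2CO | intermediate (not isolated)
14 | (2E)-3-[(2S,3S)-3-(4-hydroxy-3,5-dimethoxyphenyl)-2-(hydroxymethyl)-2,3-dihydro-1,4-benzodioxin-6-yl]prop-2-enal | COc1cc([C@@H]2Oc3cc(/C=C/C=O)ccc3O[C@H]2CO)cc(OC)c1O | target

**Totals**
Total step count: 8. Longest linear sequence: 8 steps (1 → 14).

**Three steps most likely to fail**

Step 6 (tandem epoxide opening and SNAr). The phenoxide of 8 is a weak nucleophile for a cis-disubstituted epoxide, the electron-rich benzylic carbon may leak toward an SN1 pathway (which would give some cis-dioxane), and the heat needed for the SNAr may degrade material. The fallback sets out from 7 and separates the two events. Epoxide 7 is opened at 60–70 °C (Cs2CO3, DMF) with commercial 4-bromo-3-hydroxybenzaldehyde (O=Cc1ccc(Br)c(O)c1), whose aryl bromide is inert under these conditions, to give the isolable 4-bromo-3-{(1S,2S)-1-[3,5-dimethoxy-4-(methoxymethoxy)phenyl]-2-hydroxy-3-(triphenylmethoxy)propoxy}benzaldehyde F1. The ring is then closed by a palladium-catalysed intramolecular C–O coupling instead of SNAr (Pd(OAc)2, racemic 2-(di-tert-butylphosphino)-1,1'-binaphthyl, Cs2CO3, toluene, 80 °C), which proceeds with retention at the carbinol carbon and is favoured by the electron-poor aryl bromide. It comes back to the route at 10.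

Step 3 (asymmetric epoxidation of the electron-rich Z-cinnamate). Possible problems are leakage to the trans-epoxide through the stepwise radical pathway, an ee below the expected range, or ring chlorination by hypochlorite. The fallback sets out from 4 and moves the stereo-defining step to a directed epoxidation. Ester 4 is reduced with iBu2AlH (CH2Cl2, −78 °C) to (2Z)-3-[3,5-dimethoxy-4-(methoxymethoxy)phenyl]prop-2-en-1-ol F2. Sharpless asymmetric epoxidation of F2 (Ti(OiPr)4, L-(+)-diisopropyl tartrate, tBuOOH, 4 Å molecular sieves, CH2Cl2, −20 °C, short reaction time and buffered work-up because the product is acid-sensitive) then delivers the (2S,3R) cis-epoxy alcohol. It comes back to the route at 6 and skips step 4.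

Step 7 (Wittig with the formyl ylide). The product enal is more electrophilic than the electron-rich aldehyde 10, so a second olefination to the dienal or incomplete conversion can cut the yield. The fallback sets out from 10 and builds the enal by oxidation-state adjustment instead. Horner–Wadsworth–Emmons reaction with triethyl phosphonoacetate (LiCl, DBU, MeCN, rt) gives ethyl (2E)-3-{(2S,3S)-3-[3,5-dimethoxy-4-(methoxymethoxy)phenyl]-2-[(triphenylmethoxy)methyl]-2,3-dihydro-1,4-benzodioxin-6-yl}prop-2-enoate F3, which cannot over-react. Reduction with iBu2AlH (CH2Cl2, −78 °C) gives (2E)-3-{(2S,3S)-3-[3,5-dimethoxy-4-(methoxymethoxy)phenyl]-2-[(triphenylmethoxy)methyl]-2,3-dihydro-1,4-benzodioxin-6-yl}prop-2-en-1-ol F4, and selective allylic oxidation with MnO2 (CH2Cl2, rt) gives the enal. It comes back to the route at 12.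

**Further compounds**
F1 | step 6 | 4-bromo-3-{(1S,2S)-1-[3,5-dimethoxy-4-(methoxymethoxy)phenyl]-2-hydroxy-3-(triphenylmethoxy)propoxy}benzaldehyde | COCOc1c(OC)cc(cc1OC)[C@H](Oc2cc(C=O)ccc2Br)[C@@H](O)COC(c3ccccc3)(c4ccccc4)c5ccccc5
F2 | step 3 | (2Z)-3-[3,5-dimethoxy-4-(methoxymethoxy)phenyl]prop-2-en-1-ol | OC/C=C\c1cc(OC)c(OCOC)c(OC)c1
F3 | step 7 | ethyl (2E)-3-{(2S,3S)-3-[3,5-dimethoxy-4-(methoxymethoxy)phenyl]-2-[(triphenylmethoxy)methyl]-2,3-dihydro-1,4-benzodioxin-6-yl}prop-2-enoate | COCOc1c(OC)cc(cc1OC)[C@@H]2Oc3cc(/C=C/C(=O)OCC)ccc3O[C@H]2COC(c4ccccc4)(c5ccccc5)c6ccccc6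
F4 | step 7 | (2E)-3-{(2S,3S)-3-[3,5-dimethoxy-4-(methoxymethoxy)phenyl]-2-[(triphenylmethoxy)methyl]-2,3-dihydro-1,4-benzodioxin-6-yl}prop-2-en-1-ol | COCOc1c(OC)cc(cc1OC)[C@@H]2Oc3cc(/C=C/CO)ccc3O[C@H]2COC(c4ccccc4)(c5ccccc5)c6ccccc6
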